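I start from a small charge: if every step is first order, a smaller and a larger charge trace the same percent curves.

| flask | substrate | remark | time |
|---|---|---|---|
| north-east | 1.5 M | the very flask that is asked about, followed so far |  |
| south | 3 M | run made earlier |  |
| flask | 1.5 M |  | 1.5 h |

- north-east (time / min: target / %, substrate / %): 10.0: 31.8, 14.4; 20.0: 30.6, 8.7; 25.0: 28.9, 8.5; 40.0: 25.6, 7.9; 50.0: 24.6, 7.9
- south (time / min: target / %, substrate / %): 3.00: 22.3, 46.8; 6.00: 30.3, 24.6; 10.0: 32.1, 14.0; 12.0: 32.5, 10.7; 15.0: 32.3, 10.3; 20.0: 31.5, 9.1

(standard deviation of a reading: 0.5 percentage points)

- violet: at 1.5 h take out 90% of the target then present, then wait 3.0 h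
- ochre: change nothing and wait 3.0 h more
- green: at 1.5 h add substrate, 50.0% of the amount charged, then wait 3.0 h

- target that was removed still counts
- additions bring no volume worth counting

1. target, in percent of the substrate first charged, at 1.5 h
2. which option adds most target ("none" when 2 percentage points or less is all one gets) (violet / ochre / green / none)
3. target present, with what was taken out counted in, in percent of the substrate first charged, after ochre
4. target present, with what was taken out counted in, in percent of the substrate first charged, after green

The runs agree with that. At 10.0 min the north-east run holds 31.8% target and 14.4% substrate, and the south run, with 3 M, holds 32.1% and 14.0% at 10.0 min. Those gaps are within the scatter of 0.5 percentage points, so I expect the charge to change no percentage.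

Next comes time. From 25.0 min to 50.0 min the target in the north-east run falls at 0.00644 min⁻¹. Continued to 1.5 h, that gives 19.0%. Substrate reads 7.9% and 7.9% at the last two readings, so I assume a reversible flask coming to rest. I therefore carry that number as the resting share, the part of the material in the flask that stands as target at rest. Ochre then stays within 2 points of now.

Green brings more material, and the share applies to it: 28.5%.

Violet banks 17.1% of target. A first pass adds the share of a full charge and gives 36.1%. But the flask now holds less, so I put that removal back in and go round once more: 32.9%. That is more than green.

The forecast says 21% now, 13% after ochre and 20% after green, and it picks violet: “violet wins in every picture”. My green stands higher.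

The flask gives 20.0% now, 17.8% after ochre and 26.7% after green, and violet gains 12 points, against 6.7 points for green and −2.3 points for ochre.

    substrate ⇌ isomer of the product B (K = 10.7, k = 0.125 min⁻¹)
    substrate ⇌ target (K = 2.70, k = 0.112 min⁻¹)
    substrate ⇌ dormant form (K = 0.720, k = 0.0247 min⁻¹)
    substrate ⇌ isomer of the product A (K = 0.110, k = 0.00975 min⁻¹)

Green over ochre is 1.50, the 150% of the rule, with a resting share of 17.8% in place of my 19.0%. Substrate's forward half-life is 5.5 min towards isomer of the product B and 6.2 min towards target, and its equilibrium constant is larger towards that isomer, 10.7 against 2.7. At 900 min the flask holds 70.3% of that isomer and 17.7% target. For the neighbour flask with 0.60 M, my share gives c(target) = 0.114 M; at 90.0 min it holds 20.0%, which is 0.120 M.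

The readings were computed from invented constants, and the scatter is random.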